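In a closed flask the charged starting material stands as starting material, catalyst intermediate or target, so the 1.6 percentage points missing from the last dusk reading is read as catalyst intermediate, which is 29.6% of the catalyst charged in the dusk run.

| setting | dusk | flask |
|---|---|---|
| starting material | 0.47 M | 0.94 M |
| free catalyst | 5.4 mol% | 5.4 mol% |
| remark | run made earlier |  |
| time |  | 8.0 min |

dusk run (percent of the starting material charged)

| time / s | target / % | starting material / % |
|---|---|---|
| 10.0 | 0.3 | 98.1 |
| 15.0 | 1.6 | 96.9 |
| 20.0 | 1.9 | 96.1 |
| 30.0 | 4.3 | 94.5 |
| 40.0 | 4.8 | 94.5 |
| 50.0 | 5.6 | 92.8 |

(standard deviation of a reading: 0.5 percentage points)

1. the target in the flask at 8.0 min, as a percentage of the starting material charged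
2. the starting material in the flask at 8.0 min, as a percentage of the starting material charged

At equal loading and with a minority of the catalyst bound, the share of the charge converted per second grows about in step with c(starting material), which gives 1.08. This is the charge number, the dusk share converted per second multiplied by the concentration ratio and the flask's time. It counts how many charges the opening rate would convert, and on a pseudo-first-order fall 0.693 marks the point where target equals starting material. The flask stands above that mark, so this reckoning gives 66.0% target and 34.0% starting material. One number is not quite enough, though: with the catalyst partly bound the rate may grow less than the concentration, and with no growth the number is 0.538 and the target 41.6%; this reckoning stays near the upper figure.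

The forecast stood lower, at 30% target (17% to 47%) and 69% starting material (51% to 82%), noting that “the rate seems to sag slightly”.

The flask gives 61.4% target and 37.5% starting material.

    catalyst intermediate → free catalyst + target (k = 0.0707 /s)
    2 free catalyst → spent catalyst (k = 0.0107 /M/s)
    starting material + free catalyst ⇌ catalyst intermediate (K = 1.02 /M, k = 1.64 /M/s)

The flask's target lies 4.5 points under the charge number's figure. Two things acting together hold the flask at that target, the backward run from catalyst intermediate to starting material and free catalyst, and the time allowed: the same flask without the backward run holds >99.9% target, and left ten times as long it holds 99.8%. A second flask at 0.56 M, with the same loading and time, has a charge number of 0.641, below the mark, which gives 47.3% target, and that flask holds 48.2%.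

The runs were computed with made-up constants, and the scatter is random.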